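I judge this flask by one ratio, product made per initiator charged, and leave the clock out of it.

common to all: substrate 0.30 M
- teal: coupling partner 5 equiv; initiator 8.8 mol%; temperature 0 °C; the very flask that is asked about, followed so far
- red: coupling partner 5 equiv; initiator 13 mol%; temperature −5 °C; run made earlier
- flask: coupling partner 5.00 equiv; initiator 8.8 mol%; temperature 0 °C; time 40 min

- teal (time / min: product / %): 2.00: 54.7; 6.00: 66.5; 12.0: 66.6; 15.0: 62.4; 25.0: 65.5; 30.0: 66.1; 40.0: 65.6
- red (time / s: product / %): 10.0: 7.1; 15.0: 13.9; 20.0: 15.9; 30.0: 19.3; 40.0: 23.6; 50.0: 29.8

(scatter of a reading: 1 percentage point)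

- removed product is counted in
- the earlier runs were read with a standard deviation of 1 percentage point
- additions bring no volume worth counting

- dusk: at 40 min take out 90 % of the product then present, then wait 80 min
- summer: at 40 min add coupling partner, 50.0 % of the amount charged, then wait 80 min
- noon: at 40 min raise the temperature by 20 K, then wait 80 min
- dawn: change nothing and wait 80 min more

1. product, in percent of the substrate first charged, at 40 min
2. which option adds most product ("none" when 2 percentage points or less is all one gets) (dusk / summer / noon / dawn / none)
3. product present, with what was taken out counted in, in percent of the substrate first charged, after dusk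
4. product present, with what was taken out counted in, in percent of the substrate first charged, after noon

In the teal flask, the reading at 6.00 min and the one at 40.0 min differ by 0.9 percentage points, about one standard deviation, so more time is not what the flask wants. My plateau, from the readings from 25.0 min on, is 65.7 %, which leaves 34.3 % of the substrate not turned into product. Two amounts stay to be compared: product made and initiator charged.

Their quotient is 7.47. It is a rate of product over a rate of initiator loss, summed up, so time cancels. I call it the chain yield, a crude kinetic chain length. For the red run's loading it gives 97.1 %, but that run ends at 29.8 % and still rising, so it tests nothing.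

Reading the stop as lost initiator and not as equilibrium is my judgement. I commit to 65.7 % at the asked time and to no option clearing 2 points.

The forecast gives 65.6 %, 65.8 % after dusk, 65.8 % after noon, and best none: “So I expect dead chemistry: no option adds anything”.

The flask gives 65.6 %, 65.6 % after dusk, 65.6 % after noon, and best none.

    initiator → 2 initiating radical (k = 0.0200 s⁻¹, Ea = 67.0 kJ mol⁻¹)
    substrate + initiating radical → capped initiator + first chain carrier (k = 4.20 × 10⁵ L mol⁻¹ s⁻¹, Ea = 9.00 kJ mol⁻¹)
    coupling partner + first chain carrier ⇌ product + second chain carrier (K = 0.310, k = 1800 L mol⁻¹ s⁻¹, Ea = 40.0 kJ mol⁻¹, ΔH = 35.0 kJ mol⁻¹)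
    substrate + second chain carrier → released group + first chain carrier (k = 9200 L mol⁻¹ s⁻¹, Ea = 28.0 kJ mol⁻¹)
    2 first chain carrier → ended chains (k = 2.70 × 10⁸ L mol⁻¹ s⁻¹, Ea = 10.0 kJ mol⁻¹)
    coupling partner ⇌ dormant form (K = 0.120, k = 0.0140 s⁻¹, Ea = 80.0 kJ mol⁻¹, ΔH = −61.0 kJ mol⁻¹)
    (constants at 0 °C)

In the teal flask, the step of substrate with second chain carrier gives substrate a half-life of 1.3 min at 0.690 min. At 40.0 min that half-life is 5200 h, far longer than the 80 min wait, with 0 % of the initiator left. The result puts this flask's chain yield at 7.46. Carried to the neighbour flask with 2.2 mol% of initiator, my 7.47 gives 16.4 %, but that flask ends higher, at 44.4 %, with 0 % of its initiator and 51.2 % of its substrate left.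

All runs stem from a simulated flask on assumed constants; the scatter is artificial.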